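Count the L that is left, not the product made, and read the order in L from that count.

in all of them: Z 0.1 mol%; X 22 µM
- Tuesday's: D 0.025 M; E 0.025 M; L 0.75 equiv; run made earlier
- Friday's: D 0.025 M; E 0.025 M; L 3 equiv; run made earlier
- Monday's: D 0.013 M; E 0.013 M; L 1.5 equiv; run made earlier
- flask: D 0.025 M; E 0.025 M; L 1.50 equiv

| run | time / min | Q / % | D / % |
|---|---|---|---|
| Tuesday's | 0.667 | 2.4 | 48.1 |
| Tuesday's | 2.00 | 7.1 | 43.4 |
| Tuesday's | 3.00 | 8.3 | 42.1 |
| Tuesday's | 5.00 | 11.3 | 38.2 |
| Tuesday's | 8.00 | 14.4 | 35.1 |
| Tuesday's | 10.0 | 16.7 | 34.8 |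
| Tuesday's | 12.0 | 17.4 | 32.5 |
| Friday's | 0.667 | 9.3 | 39.3 |
| Friday's | 2.00 | 21.3 | 28.1 |
| Friday's | 3.00 | 26.8 | 23.4 |
| Friday's | 5.00 | 33.9 | 15.5 |
| Friday's | 8.00 | 38.9 | 9.8 |
| Friday's | 10.0 | 42.3 | 8.4 |
| Friday's | 12.0 | 44.0 | 6.9 |
| Monday's | 1.00 | 2.8 | 46.7 |
| Monday's | 3.00 | 5.1 | 45.3 |
| Monday's | 6.00 | 9.0 | 40.2 |
| Monday's | 8.00 | 11.4 | 38.4 |
| Monday's | 12.0 | 15.0 | 35.7 |

(each reading ± 0.5 percentage points)

- Z is single-handed; D and E are mirror images of each other, charged as a racemate, each of them at the stated concentration
- steps that have been proposed: Z + X <-> J; L + Z + E -> Z + G; L + Z + D -> Z + Q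

* apparent order in Z when 30% of the D and E together are converted (percent change of the rate of making Q for one percent more Z charged)
* apparent order in L when 30% of the D and E together are converted (percent change of the rate of making Q for one percent more L charged)

Run the flask slowly. In the first instants the whole charge of L stands. At 0.667 min, Friday's run has made 9.3% of Q and Tuesday's 2.4%, a ratio, as read, of 3.88 for 4.00 times the L, so take the rate as proportional to cL.

In the middle, each conversion takes one L, whether it takes D or E. At a fixed conversion of a fixed charge of D and E, the L used is therefore a fixed amount: at 30% it is 0.0150 M out of 0.0375 M charged. In the flask 60.0% of the L charged stands at that moment; call this the L fraction left. One percent more L charged leaves the L used as it was, so cL at that conversion rises by that percent divided by that fraction, and with a rate proportional to cL this gives an order of 1.67 (my own reckoning). The proposed step from Z and X to J may also take Z away with time, and Friday's run, with more L, is ahead of Tuesday's at 3.00 min, so I expect a little more than that.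

At the end of the flask L is the limiting reagent: its charge is 75.0% of D and E together.

The forecast gave 1.25 for Z and 1.3 for L, holding that "the reaction is first order in L"; my count gives 1.67 for L.

    Z + X ⇌ J (K = 44000 M⁻¹, k = 5600 M⁻¹ min⁻¹)
    L + Z + E → Z + G (k = 95000 M⁻² min⁻¹)
    L + Z + D → Z + Q (k = 1.90 × 10⁵ M⁻² min⁻¹)

The flask gives 1.9 for L and 1.3 for Z. It reaches 30% at 4.24 min, with free Z at 85.9% after 1.50 min and 67.3% after 7.50 min. In Friday's run the L fraction left is 80.0%, so cL there stands 2.67 times the flask's at the same conversion. Friday's Q rate, as a reading averaged from 0.667 min to 3.00 min, is 0.00375 M min⁻¹, which is 3.13 times the flask's 0.00120 M min⁻¹ at 30% conversion.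

(All runs were generated by integration for substances that don't exist, and the scatter is random.)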